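- grey: substrate 2 M; the very flask that is asked about, followed so far
- flask: substrate 2.0 M; time 12 d

- grey (time / d: single ring / %, ring dimer / %): 0.208: 27.1, 28.8; 0.333: 27.2, 31.7; 0.500: 27.5, 35.1; 0.833: 26.5, 36.9; 1.67: 27.5, 39.2; 2.50: 27.3, 36.3

(each reading ± 1 percentage point)

- in percentages every species weighs as the substrate in it: one open dimer or ring dimer counts as two
- in percentages every species weighs as the substrate in it: one open trimer counts as three
- steps thought possible: substrate -> single ring; 2 substrate -> open dimer; substrate + open dimer -> open trimer; open dimer -> ring dimer; single ring <-> isomer of the product; substrate -> decomposition product
- the reaction counts as stopped when no species that holds the substrate changes by six tenths of a point or more over the second half of the time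

- at 12 d, what has stopped the reaction, if anything has (all of the substrate has reacted / it is still moving / forward and back rates have come level)
- how much single ring there is at 12 d, in percent of the substrate charged
- how much ring dimer there is at 12 d, in percent of the substrate charged

Slow drift is what you should look for in this flask. In the grey readings, single ring averages 27.2% from 0.208 d to 2.50 d, with no drift beyond the scatter of 1 percentage point, while ring dimer climbs from 28.8% at 0.208 d and then averages 37.5% from 0.833 d on, its last reading standing below the one before. Carry one number, s = 0.689 L mol⁻¹, the selectivity factor: ring dimer divided by single ring, per unit of substrate charged. Ring dimer comes through a step taking 2 substrate and single ring through a step taking one, so I expect their ratio to follow the charge. Don't change the charge, then. At 2.0 M, s gives a ratio of 1.38, and I commit to those averages at 12 d.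

The forecast says 27.2% single ring and 37.8% ring dimer, slightly more ring dimer than my average, and all of the substrate has reacted: “the reaction stopped because the substrate ran out”.

The flask gives 27.6% single ring and 38.9% ring dimer, and on what stopped it the answer is the same: all of the substrate has reacted. The forecast held.

    substrate → single ring (k = 1.10 h⁻¹)
    2 substrate → open dimer (k = 0.880 L mol⁻¹ h⁻¹)
    substrate + open dimer → open trimer (k = 0.650 L mol⁻¹ h⁻¹)
    open dimer → ring dimer (k = 0.230 h⁻¹)
    single ring ⇌ isomer of the product (K = 0.490, k = 0.800 h⁻¹)
    substrate → decomposition product (k = 2.60 × 10⁻⁴ h⁻¹)

By 2.40 d, substrate stood at 0% and its conversion into single ring had 100% of its turnover behind it. Open dimer was down to 0.0523% at 1.20 d, and ring dimer still stands at 38.9% at 120 d. The ratio in this flask at 12 d is 1.41.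

In the neighbour flask with 1.2 M of substrate, s gives 0.827. That flask computes to 34.2% ring dimer and 35.6% single ring, a ratio of 0.961, lower than at 2.0 M but higher than s gave.

Readings and results stem from a simulated flask for substances that don't exist; noise was put on by code.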